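The target is numbered as a tetralin: C1 carries the guaiacyl ring (ring C), and C2 and C3 carry the hydroxymethyl carbons C2a and C3a. The 1,4-diol C2a–C2–C3–C3a is then the reduced form of a γ-butyrolactone. The route rests on closing that temporary lactone across C2–C3. An achiral 3-arylpropyl diazoacetate undergoes catalyst-controlled carbene insertion into a C3–H bond, which forges C2–C3 and the C3 stereocentre in one operation. C3 then relays its configuration: a trans aldol at C2 with O-benzylvanillin, Friedel–Crafts closure of ring B (C1–C8a) onto the symmetric syringyl ring A, lactone reduction and debenzylation.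

Key step: step 5

Remarks and assumptions:
- Atom labels: ring A is the aromatic ring C4a/C5–C8/C8a (C6 OMe, C7 OH, C8 OMe). Ring B is C1–C2–C3–C4–C4a–C8a. Ring C is the 4-hydroxy-3-methoxyphenyl group. The target is (1R,2S,3S), all-trans.
- Rh2(4S-MPPIM)4 is the divalent-rhodium complex dirhodium tetrakis[methyl (4S)-2-oxo-1-(3-phenylpropanoyl)imidazolidine-4-carboxylate]. It is a commercial catalyst and is also taken as available by ligand exchange on Rh2(OAc)4.
- Assumption: the 4S catalyst delivers the (S)-lactone, the 4R catalyst favouring the (R)-series for 3-arylpropyl diazoacetates. If a trial showed the opposite sense, the mirror-image catalyst would be used with no other change.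
- The catalyst-bound carbene of step 5 is a catalytic-cycle species. It is described in the Why line and not numbered.
- Compound 11 is carried as both C1 carbinol epimers, which converge in step 7.

Step 1
Reactants: 1 4-allyl-2,6-dimethoxyphenol (methoxyeugenol)
Product: 2 5-allyl-2-(benzyloxy)-1,3-dimethoxybenzene
Conditions: BnBr, K2CO3, DMF, 60 °C
Reagents that add atoms: benzyl bromide, BrCc1ccccc1
Why: Williamson ether synthesis on the phenoxide of 1 installs a benzyl ether that should survive the borane, base, carbene, acid and hydride steps and is removed last by hydrogenolysis.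

Step 2
Reactants: 2 5-allyl-2-(benzyloxy)-1,3-dimethoxybenzene
Product: 4 3-[4-(benzyloxy)-3,5-dimethoxyphenyl]propan-1-ol, via B-alkyl-9-BBN adduct 3 (not isolated)
Conditions: 9-BBN, THF, 0 °C to rt; then NaOH aq, H2O2, 0 °C to rt
Reagents that add atoms: hydrogen peroxide, OO (oxygen of 4); 9-borabicyclo[3.3.1]nonane, B1C2CCCC1CCC2 (boron and bicycle of 3 only)
Why: Brown hydroboration–oxidation with the bulky 9-BBN should place boron on the terminal carbon of the allyl group, and alkaline peroxide should then give the primary alcohol without touching the arene or the benzyl ether.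

Step 3
Reactants: 4 3-[4-(benzyloxy)-3,5-dimethoxyphenyl]propan-1-ol
Product: 5 3-[4-(benzyloxy)-3,5-dimethoxyphenyl]propyl bromoacetate
Conditions: BrCH2COBr, NaHCO3, MeCN, 0 °C
Reagents that add atoms: bromoacetyl bromide, BrCC(Br)=O
Why: O-acylation of a primary alcohol by an acyl bromide (esterification), with NaHCO3 as a non-nucleophilic acid scavenger so that the α-bromide is not displaced.

Step 4
Reactants: 5 3-[4-(benzyloxy)-3,5-dimethoxyphenyl]propyl bromoacetate
Product: 7 3-[4-(benzyloxy)-3,5-dimethoxyphenyl]propyl diazoacetate, via ditosylhydrazinyl acetate 6 (not isolated)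
Conditions: TsNHNHTs, DBU, THF, 0 °C
Reagents that add atoms: N,N'-ditosylhydrazine, Cc1ccc(S(=O)(=O)NNS(=O)(=O)c2ccc(C)cc2)cc1
Why: The sulfonyl hydrazide anion should displace bromide (SN2) to give 6, and DBU should then expel two p-toluenesulfinate ions in a Bamford–Stevens-type elimination to unveil the diazoacetate under mild conditions.

Step 5
Reactants: 7 3-[4-(benzyloxy)-3,5-dimethoxyphenyl]propyl diazoacetate
Product: 8 (S)-4-[4-(benzyloxy)-3,5-dimethoxybenzyl]dihydrofuran-2(3H)-one
Conditions: Rh2(4S-MPPIM)4 (1 mol %), CH2Cl2, reflux, slow addition of 7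
Reagents that add atoms: none
Why: The dirhodium carboxamidate should decompose the diazo group of 7 with loss of N2 to a catalyst-bound electrophilic carbene at C2, which inserts into one C3–H bond through a concerted three-centre transition state (hydride-like shift to the carbene carbon as C2–C3 forms). The closest known reaction type is the enantioselective intramolecular C–H insertion of alkyl diazoacetates catalysed by chiral dirhodium carboxamidates, which is established for 3-arylpropyl diazoacetates. One ring is closed, the γ-butyrolactone O–C2a(=O)–C2–C3–C3a, by a 1,5-insertion in which C2–C3 is the ring-forming bond. The single new stereocentre C3 is under catalyst control: the chiral imidazolidinone-carboxylate ligands distinguish the two enantiotopic hydrogens of the C3 methylene, and the 4S catalyst is expected to give the (S)-lactone. The step needs regioselectivity for C3–H over the benzylic C4–H (six-membered ring) and the O–CH2 C3a–H (four-membered ring), and chemoselectivity over carbene addition to the electron-rich ring A and over carbene dimerisation; the geometric preference for the five-membered transition state, the attenuated electrophilicity of the carboxamidate-bound carbene and slow addition of 7 should secure them.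

Step 6
Reactants: 8 (S)-4-[4-(benzyloxy)-3,5-dimethoxybenzyl]dihydrofuran-2(3H)-one; 9 4-(benzyloxy)-3-methoxybenzaldehyde (O-benzylvanillin)
Product: 11 (3R,4S)-3-{[4-(benzyloxy)-3-methoxyphenyl](hydroxy)methyl}-4-[4-(benzyloxy)-3,5-dimethoxybenzyl]dihydrofuran-2(3H)-one as a mixture of C1 carbinol epimers, via lithium enolate 10 (not isolated)
Conditions: LiN(iPr)2, THF, −78 °C; then 9, −78 °C; NH4Cl aq
Reagents that add atoms: none
Why: Aldol addition of the lithium lactone enolate to a non-enolisable aldehyde should occur on the enolate face anti to the C3 arylmethyl group, setting C2 trans to C3 by substrate control, while the C1 carbinol configuration is irrelevant because C1 is ionised in the next step.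

Step 7
Reactants: 11 (3R,4S)-3-{[4-(benzyloxy)-3-methoxyphenyl](hydroxy)methyl}-4-[4-(benzyloxy)-3,5-dimethoxybenzyl]dihydrofuran-2(3H)-one
Product: 13 (3aS,9R,9aS)-7-(benzyloxy)-9-[4-(benzyloxy)-3-methoxyphenyl]-6,8-dimethoxy-3a,4,9,9a-tetrahydronaphtho[2,3-c]furan-1(3H)-one, via benzylic cation 12 (not isolated)
Conditions: CF3CO2H, CH2Cl2, 0 °C to rt
Reagents that add atoms: none
Why: Intramolecular Friedel–Crafts alkylation: acid ionises the benzylic alcohol to the p-benzyloxy-stabilised cation 12, which is attacked by ring A at the position ortho to the chain and para to a methoxy group (both ortho positions are equivalent), closing ring B through a chair-like transition state that places ring C pseudo-equatorial and so sets C1 trans to C2 by substrate control.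

Step 8
Reactants: 13 (3aS,9R,9aS)-7-(benzyloxy)-9-[4-(benzyloxy)-3-methoxyphenyl]-6,8-dimethoxy-3a,4,9,9a-tetrahydronaphtho[2,3-c]furan-1(3H)-one
Product: 14 [(1R,2S,3S)-7-(benzyloxy)-1-[4-(benzyloxy)-3-methoxyphenyl]-6,8-dimethoxy-1,2,3,4-tetrahydronaphthalene-2,3-diyl]dimethanol
Conditions: LiAlH4, THF, 0 °C to rt; then H2O, NaOH aq
Reagents that add atoms: none
Why: Hydride reduction of the lactone to the 1,4-diol should be faster than enolisation at C2, so the three stereocentres are carried through unchanged.

Step 9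
Reactants: 14 [(1R,2S,3S)-7-(benzyloxy)-1-[4-(benzyloxy)-3-methoxyphenyl]-6,8-dimethoxy-1,2,3,4-tetrahydronaphthalene-2,3-diyl]dimethanol
Product: 15 [(1R,2S,3S)-7-hydroxy-1-(4-hydroxy-3-methoxyphenyl)-6,8-dimethoxy-1,2,3,4-tetrahydronaphthalene-2,3-diyl]dimethanol
Conditions: H2 (1 atm), Pd/C, EtOAc–MeOH, rt
Reagents that add atoms: none
Why: Catalytic hydrogenolysis should cleave both aryl benzyl ethers while the diarylmethine C–C bonds, the methyl ethers and the primary alcohols are inert.

Compound list
1 | 4-allyl-2,6-dimethoxyphenol (methoxyeugenol) | C=CCc1cc(OC)c(O)c(OC)c1 | starting material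
2 | 5-allyl-2-(benzyloxy)-1,3-dimethoxybenzene | C=CCc1cc(OC)c(OCc2ccccc2)c(OC)c1 | intermediate
3 | 9-{3-[4-(benzyloxy)-3,5-dimethoxyphenyl]propyl}-9-borabicyclo[3.3.1]nonane | COc1cc(CCCB2C3CCCC2CCC3)cc(OC)c1OCc1ccccc1 | intermediate (not isolated)
4 | 3-[4-(benzyloxy)-3,5-dimethoxyphenyl]propan-1-ol | COc1cc(CCCO)cc(OC)c1OCc1ccccc1 | intermediate
5 | 3-[4-(benzyloxy)-3,5-dimethoxyphenyl]propyl bromoacetate | COc1cc(CCCOC(=O)CBr)cc(OC)c1OCc1ccccc1 | intermediate
6 | 3-[4-(benzyloxy)-3,5-dimethoxyphenyl]propyl [1,2-bis(4-methylbenzenesulfonyl)hydrazin-1-yl]acetate | COc1cc(CCCOC(=O)CN(NS(=O)(=O)c2ccc(C)cc2)S(=O)(=O)c2ccc(C)cc2)cc(OC)c1OCc1ccccc1 | intermediate (not isolated)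
7 | 3-[4-(benzyloxy)-3,5-dimethoxyphenyl]propyl diazoacetate | COc1cc(CCCOC(=O)C=[N+]=[N-])cc(OC)c1OCc1ccccc1 | intermediate
8 | (S)-4-[4-(benzyloxy)-3,5-dimethoxybenzyl]dihydrofuran-2(3H)-one | COc1cc(C[C@@H]2COC(=O)C2)cc(OC)c1OCc1ccccc1 | intermediate
9 | 4-(benzyloxy)-3-methoxybenzaldehyde (O-benzylvanillin) | COc1cc(C=O)ccc1OCc1ccccc1 | starting material
10 | lithium enolate of 8 (lithium (S)-4-[4-(benzyloxy)-3,5-dimethoxybenzyl]-4,5-dihydrofuran-2-olate) | [Li+].COc1cc(C[C@@H]2COC([O-])=C2)cc(OC)c1OCc1ccccc1 | intermediate (not isolated)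
11 | (3R,4S)-3-{[4-(benzyloxy)-3-methoxyphenyl](hydroxy)methyl}-4-[4-(benzyloxy)-3,5-dimethoxybenzyl]dihydrofuran-2(3H)-one, both C1 carbinol epimers | COc1cc(C[C@@H]2COC(=O)[C@H]2C(O)c2ccc(OCc3ccccc3)c(OC)c2)cc(OC)c1OCc1ccccc1 | intermediate
12 | [4-(benzyloxy)-3-methoxyphenyl]{(3S,4S)-4-[4-(benzyloxy)-3,5-dimethoxybenzyl]-2-oxotetrahydrofuran-3-yl}methylium trifluoroacetate (C1 cation) | COc1cc(C[C@@H]2COC(=O)[C@H]2[CH+]c2ccc(OCc3ccccc3)c(OC)c2)cc(OC)c1OCc1ccccc1.[O-]C(=O)C(F)(F)F | intermediate (not isolated)
13 | (3aS,9R,9aS)-7-(benzyloxy)-9-[4-(benzyloxy)-3-methoxyphenyl]-6,8-dimethoxy-3a,4,9,9a-tetrahydronaphtho[2,3-c]furan-1(3H)-one (all-trans, trans-fused lactone) | COc1cc([C@@H]2c3c(cc(OC)c(OCc4ccccc4)c3OC)C[C@@H]3COC(=O)[C@@H]23)ccc1OCc1ccccc1 | intermediate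
14 | [(1R,2S,3S)-7-(benzyloxy)-1-[4-(benzyloxy)-3-methoxyphenyl]-6,8-dimethoxy-1,2,3,4-tetrahydronaphthalene-2,3-diyl]dimethanol | COc1cc([C@@H]2c3c(cc(OC)c(OCc4ccccc4)c3OC)C[C@H](CO)[C@H]2CO)ccc1OCc1ccccc1 | intermediate
15 | [(1R,2S,3S)-7-hydroxy-1-(4-hydroxy-3-methoxyphenyl)-6,8-dimethoxy-1,2,3,4-tetrahydronaphthalene-2,3-diyl]dimethanol (CNP0325829.1) | COc1cc([C@@H]2c3c(cc(OC)c(O)c3OC)C[C@H](CO)[C@H]2CO)ccc1O | target

Total step count: 9. Longest linear sequence: 9 steps (1 to 15); aldehyde 9 enters in step 6.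

Steps most likely to fail

Step 5 (key step). The carbene may be diverted into dimerisation, insertion at the benzylic C4–H or addition to ring A, or the two enantiotopic C3 hydrogens may be discriminated insufficiently. The fallback sets out from 2, returns at 8, and still closes the lactone ring across C2–C3.
- Dihydroxylation of 2 (OsO4 cat., N-methylmorpholine N-oxide, acetone–H2O) should give racemic 3-[4-(benzyloxy)-3,5-dimethoxyphenyl]propane-1,2-diol F1.
- Selective acylation of the primary hydroxyl with (diethoxyphosphoryl)acetic acid (EDC, DMAP, CH2Cl2, 0 °C) should give 3-[4-(benzyloxy)-3,5-dimethoxyphenyl]-2-hydroxypropyl (diethoxyphosphoryl)acetate F2.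
- Dess–Martin oxidation of the secondary alcohol should give 3-[4-(benzyloxy)-3,5-dimethoxyphenyl]-2-oxopropyl (diethoxyphosphoryl)acetate F3.
- Intramolecular Horner–Wadsworth–Emmons olefination (LiCl, DBU, MeCN) should close the butenolide 4-[4-(benzyloxy)-3,5-dimethoxybenzyl]furan-2(5H)-one F4 by forming C2=C3.
- Enantioselective conjugate reduction with a ligated copper hydride (CuCl2·2H2O, NaOtBu, the enantiomer of p-tol-BINAP that gives the S product, polymethylhydrosiloxane, toluene) should set C3 and give 8.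

Step 7. After ionisation the cation may lose the C2 proton (dehydration to the benzylidene lactone) instead of closing ring B, the benzyl ethers may suffer acidolysis, or facial selectivity at C1 may be poor. The fallback sets out from 11 and returns at 14, moving the ring closure to the triol stage.
- LiAlH4 reduction of 11 should give (2S,3S)-2-{[4-(benzyloxy)-3-methoxyphenyl](hydroxy)methyl}-3-[4-(benzyloxy)-3,5-dimethoxybenzyl]butane-1,4-diol F5, which has no acidic C2 hydrogen and no strained lactone.
- Mild acid (methanolic HCl or dilute CF3CO2H in CH2Cl2) should ionise C1. The C3a hydroxyl traps the cation reversibly as the lariciresinol-type tetrahydrofuran {(3S,4S)-2-[4-(benzyloxy)-3-methoxyphenyl]-4-[4-(benzyloxy)-3,5-dimethoxybenzyl]tetrahydrofuran-3-yl}methanol F6.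
- F6 re-ionises under the same conditions and should drain by Friedel–Crafts closure into the all-trans diol 14.

Step 6. Retro-aldol reversal during warming or quench, proton transfer between the enolate and the product, or incomplete anti selectivity at C2 may erode the adduct. The fallback sets out from 8 and returns at 11.
- Claisen-type C-acylation of the enolate of 8 (two equivalents of LiN(SiMe3)2, THF, −78 °C, then 4-(benzyloxy)-3-methoxybenzoyl chloride) should give (3R,4S)-3-[4-(benzyloxy)-3-methoxybenzoyl]-4-[4-(benzyloxy)-3,5-dimethoxybenzyl]dihydrofuran-2(3H)-one F7. Its acidic C2 hydrogen lets it settle in the trans configuration.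
- Ketone reduction (NaBH4, MeOH, −20 °C) should then give 11 irreversibly.

Further compounds
F1 | step 5 | 3-[4-(benzyloxy)-3,5-dimethoxyphenyl]propane-1,2-diol (racemic) | COc1cc(CC(O)CO)cc(OC)c1OCc1ccccc1
F2 | step 5 | 3-[4-(benzyloxy)-3,5-dimethoxyphenyl]-2-hydroxypropyl (diethoxyphosphoryl)acetate (racemic) | COc1cc(CC(O)COC(=O)CP(=O)(OCC)OCC)cc(OC)c1OCc1ccccc1
F3 | step 5 | 3-[4-(benzyloxy)-3,5-dimethoxyphenyl]-2-oxopropyl (diethoxyphosphoryl)acetate | COc1cc(CC(=O)COC(=O)CP(=O)(OCC)OCC)cc(OC)c1OCc1ccccc1
F4 | step 5 | 4-[4-(benzyloxy)-3,5-dimethoxybenzyl]furan-2(5H)-one | COc1cc(CC2=CC(=O)OC2)cc(OC)c1OCc1ccccc1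
F5 | step 7 | (2S,3S)-2-{[4-(benzyloxy)-3-methoxyphenyl](hydroxy)methyl}-3-[4-(benzyloxy)-3,5-dimethoxybenzyl]butane-1,4-diol (C1 carbinol epimers) | COc1cc(C[C@H](CO)[C@@H](CO)C(O)c2ccc(OCc3ccccc3)c(OC)c2)cc(OC)c1OCc1ccccc1
F6 | step 7 | {(3S,4S)-2-[4-(benzyloxy)-3-methoxyphenyl]-4-[4-(benzyloxy)-3,5-dimethoxybenzyl]tetrahydrofuran-3-yl}methanol (C2 epimers of the tetrahydrofuran) | COc1cc(C[C@@H]2COC([C@@H]2CO)c2ccc(OCc3ccccc3)c(OC)c2)cc(OC)c1OCc1ccccc1
F7 | step 6 | (3R,4S)-3-[4-(benzyloxy)-3-methoxybenzoyl]-4-[4-(benzyloxy)-3,5-dimethoxybenzyl]dihydrofuran-2(3H)-one | COc1cc(C[C@@H]2COC(=O)[C@H]2C(=O)c2ccc(OCc3ccccc3)c(OC)c2)cc(OC)c1OCc1ccccc1
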